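All constants were set for the occasion; the result is computed.

Slowness is the question in the flasks below: they differ in the loading of the catalyst D and are read at the same time.

    E + D → E.D (k1 = 21700 L mol⁻¹ s⁻¹)
    E.D → G (k2 = 220 s⁻¹)
    J + G ⇌ J.G (K3 = 2110 L mol⁻¹, k3 = 23600 L mol⁻¹ s⁻¹)
    J.G → D + X (k4 = 6.42 s⁻¹)
    X ⇌ Q (K5 = 0.24, k5 = 0.0220 s⁻¹)

| setting | violet | ochre | red | amber | green |
|---|---|---|---|---|---|
| J | 0.50 mM | 0.50 mM | 0.50 mM | 0.50 mM | 0.50 mM |
| E | 0.900 equiv | 0.900 equiv | 0.900 equiv | 0.900 equiv | 0.900 equiv |
| D | 2 mol% | 4 mol% | 8 mol% | 15 mol% | 30 mol% |
| time | 10 s | 10 s | 10 s | 10 s | 10 s |

- a step back or a flat step of under half a point counts as no turn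
- "hardly changes" means that all values lie within two and a half points (for a concentration: within two and a half percent of the largest)
- run time (violet): 10 s

- amount of X at the end, in percent of the J charged for violet, ochre, red, amber, green, in this order
- the shape of the row from first to last (falls all the way / falls, then rises / rises all the way / rises, then falls / hardly changes)

D takes up the reagent E, passes through E.D to G, G binds the substrate J as J.G, and J.G gives the product X and returns D. X then interconverts with Q. Each round uses one E and one J.

Two chemists disagree. The first holds the end-point view: E, at 0.900 equiv, is the limiting reagent, and step 5 divides what is formed between X and Q, so X ends at 72.6% of the J charged, whatever the loading. She adds that the relaxation half-life of X and Q in violet, 6.10 s, is shorter than the run. Her row hardly changes.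

I hold the clock view and add up the delays in the loop, at the starting charges. E reaches D in 0.102 s, E.D becomes G in 0.00455 s, and J.G goes on to X in 0.156 s. J meets G at 11.8 s⁻¹, but J.G falls back at 11.2 s⁻¹, faster than it goes forward at 6.42 s⁻¹, so the attempts cost 0.232 s, longer than any of the other delays. The sum is 0.495 s, the cycle time: the mean time for one D to come round once at the starting charges.

In 10 s one D then makes 20.2 rounds, so violet turns over 40.4% of J and ochre 80.8%. These are estimates at the starting charges, and J and E fall during the run. Using up the E charge at this pace takes 22.3 s in violet, longer than the run, but 1.49 s in green, shorter than the run. I commit to a row that climbs with D and then levels off below the E charge, by what has passed to Q.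

The forecast, on the clock side, gave 30%, 51%, 70%, 79.5% and 79.2%, a row that rises all the way, on the ground that at low loading “the catalyst's turnover of about 2 per second sets the yield”.

The simulation gives X at 31.5%, 53.0%, 73.7%, 79.3% and 79.0%, a row that rises all the way.

The clock view stands, and the end-point view keeps its region later on: at 100 s, X reads 72.6% in violet and 72.6% in green. A violet run without the reverse step, J.G to J + G, has by the same sum a cycle time of 0.347 s, shorter by a factor 1.43, and its X at the end is higher by a factor 1.37. That step and the early reading together give the row its shape: violet holds X at 31.5%, at 43.0% without the reverse step, and at 72.6% when read later.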